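**Retrosynthetic overview**
1. Target sulfone ⇒ benzylic C–S disconnection to 2,3-dibromo-4,5-dihydroxybenzaldehyde + MeSO2Na + one hydride (proposed one-pot reductive sulfonylation through a para-quinone methide).
2. 2,3-Dibromo-4,5-dihydroxybenzaldehyde ⇒ O-demethylation of 5,6-dibromovanillin.
3. 5,6-Dibromovanillin ⇒ two successive electrophilic brominations of vanillin (ortho to OH, then para to OMe).
4. Rings: none is formed; the single benzene ring comes intact from vanillin.

Assumption: the target has no stereocentre and no stereogenic double bond, so "single enantiomer" is taken to mean the achiral compound exactly as drawn, and no stereocontrol is needed.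

**Step 1**
Reactants: 1 vanillin (4-hydroxy-3-methoxybenzaldehyde)
Product: 2 5-bromovanillin (3-bromo-4-hydroxy-5-methoxybenzaldehyde)
Conditions: Br2 (1.05 equiv), AcOH, rt, 2 h
Reagents that add atoms: bromine, BrBr
Why: Electrophilic aromatic bromination; the free phenol is the strongest director, its para position carries the formyl group, and its one open ortho position (also meta to CHO) is brominated cleanly.

**Step 2**
Reactants: 2 5-bromovanillin (3-bromo-4-hydroxy-5-methoxybenzaldehyde)
Product: 3 5,6-dibromovanillin (2,3-dibromo-4-hydroxy-5-methoxybenzaldehyde)
Conditions: Br2 (1.5 equiv), FeBr3 (10 mol %), AcOH, rt → 60 °C, 12 h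
Reagents that add atoms: bromine, BrBr
Why: Lewis-acid-catalysed electrophilic aromatic bromination; with every ortho and para position of the hydroxyl occupied, the methoxy group directs the second bromine to its para position, next to the first bromine, giving the 2,3-dibromo pattern.

**Step 3**
Reactants: 3 5,6-dibromovanillin (2,3-dibromo-4-hydroxy-5-methoxybenzaldehyde)
Product: 4 2,3-dibromo-4,5-dihydroxybenzaldehyde
Conditions: BBr3 (3.0 equiv), CH2Cl2, −78 °C → rt, 12 h; then ice/H2O
Reagents that add atoms: none
Why: BBr3 aryl methyl ether cleavage (Lewis-acid O-demethylation); the aryl bromides are inert and the aldehyde is only reversibly complexed and returns on aqueous work-up.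

**Step 4**
Reactants: 4 2,3-dibromo-4,5-dihydroxybenzaldehyde
Product: 7 2,3-dibromo-4,5-dihydroxybenzyl methyl sulfone, via lanosol 5 (not isolated), via para-quinone methide 6 (not isolated)
Conditions: MeSO2Na (3.0 equiv), CF3CO2H/CH2Cl2 (1:2), 0 °C; Et3SiH (1.15 equiv) added over 2 h; then rt, 4 h, N2
Reagents that add atoms: sodium methanesulfinate, CS(=O)[O-].[Na+]
Why: Proposed new method: an interrupted ionic hydrogenation used as a one-pot reductive sulfonylation of a 4-hydroxybenzaldehyde, in which Et3SiH transfers one hydride to the protonated aldehyde to give lanosol 5, the para-hydroxyl expels water to give quinone methide 6 (reacting as its O-protonated benzyl cation), and methanesulfinic acid/methanesulfinate (in excess, and far more nucleophilic at sulfur than the slowly added silane is as a hydride donor) captures 6 by 1,6-addition to form the benzylic C–S bond before a second hydride can arrive, any O-bound sulfinate ester re-ionising and funnelling to the sulfone, which does not re-ionise in this medium; the closest known reaction types are the Et3SiH/CF3CO2H ionic hydrogenation of aryl aldehydes and the acid-mediated 1,6-addition of sulfinates to para-quinone methides from 4-hydroxybenzyl alcohols, and no stereocentre is formed.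

**Compound list**
1 | vanillin (4-hydroxy-3-methoxybenzaldehyde) | COc1cc(C=O)ccc1O | starting material
2 | 5-bromovanillin (3-bromo-4-hydroxy-5-methoxybenzaldehyde) | COc1cc(C=O)cc(Br)c1O | intermediate
3 | 5,6-dibromovanillin (2,3-dibromo-4-hydroxy-5-methoxybenzaldehyde) | COc1cc(C=O)c(Br)c(Br)c1O | intermediate
4 | 2,3-dibromo-4,5-dihydroxybenzaldehyde | O=Cc1cc(O)c(O)c(Br)c1Br | intermediate
5 | lanosol (2,3-dibromo-4,5-dihydroxybenzyl alcohol), formed in the flask in step 4 and not isolated | OCc1cc(O)c(O)c(Br)c1Br | intermediate
6 | para-quinone methide (2,3-dibromo-6-hydroxy-4-methylidenecyclohexa-2,5-dien-1-one), formed in the flask in step 4 and not isolated | C=C1C=C(O)C(=O)C(Br)=C1Br | intermediate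
7 | 2,3-dibromo-4,5-dihydroxybenzyl methyl sulfone (3,4-dibromo-5-[(methylsulfonyl)methyl]benzene-1,2-diol) | CS(=O)(=O)Cc1cc(O)c(O)c(Br)c1Br | target

**Totals**
Total step count: 4. Longest linear sequence: 4 steps (1 → 2 → 3 → 4 → 7).

**Three steps most likely to fail**

Step 4 (the proposed new step). The risks are a second hydride transfer to 6 giving the over-reduced cresol, Friedel–Crafts self-benzylation of the electron-rich ring by 6, and slow reduction of the hindered aldehyde. The fallback sets out from 4 and comes back to the route at 7, using known chemistry only. Compound 4 is reduced with NaBH4 (THF/H2O, 0 °C; acidification to pH 5 in the cold, extraction without alcohol solvents) to lanosol 5, which is isolated this time. Compound 5 is then warmed with MeSO2Na (3 equiv) in AcOH/H2O (1:1) at 50 °C, the known acid-mediated dehydrative sulfonylation of a 4-hydroxybenzyl alcohol, which passes through 6 and gives 7. Hydride delivery and C–S bond formation are separated in time, so no hydride donor is present when 6 forms. This fallback makes no compound outside the compound list (no new compound, F0).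

Step 2. The risks are ipso-attack of bromine at the formyl-bearing carbon para to the hydroxyl (bromodeformylation) and incomplete bromination of a ring deactivated by CHO. The fallback sets out from 2 and comes back to the route at 7; it removes the formyl group before the second bromination. Compound 2 is reduced with NaBH4 (MeOH/THF, 0 °C) to 3-bromo-4-hydroxy-5-methoxybenzyl alcohol F1. Heating F1 with MeSO2Na in aqueous HCO2H at 60 °C gives 3-bromo-4-hydroxy-5-methoxybenzyl methyl sulfone F2 by dehydrative benzylic substitution. Bromination of F2 (Br2, 1.1 equiv, AcOH, rt) goes para to the methoxy group on a ring that is no longer deactivated and has no deformylation channel, giving 2,3-dibromo-4-hydroxy-5-methoxybenzyl methyl sulfone F3. Demethylation of F3 with BBr3 (CH2Cl2, −78 °C → rt; then H2O) gives 7.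

Step 3. The risks are side reactions of the free aldehyde with BBr3 (benzal bromide formation, tar) and incomplete cleavage. The fallback sets out from 3 and comes back to the route at 7; it demethylates after the aldehyde has been reduced and uses the benzylic bromination that BBr3 then causes. Compound 3 is reduced with NaBH4 (MeOH/THF, 0 °C) to 2,3-dibromo-4-hydroxy-5-methoxybenzyl alcohol F4. BBr3 (4 equiv, CH2Cl2, −78 °C → rt; brief cold-water quench) cleaves the methyl ether and converts the benzylic alcohol into the bromide, giving 3,4-dibromo-5-(bromomethyl)benzene-1,2-diol F5. Displacement of the bromide of F5 with MeSO2Na (2 equiv, DMF, rt) gives 7. Any F5 that hydrolyses to 5 during work-up is converted to 7 by the same sulfinate in aqueous AcOH.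

**Further compounds**
F0 | step 4 | none | none
F1 | step 2 | 3-bromo-4-hydroxy-5-methoxybenzyl alcohol | COc1cc(CO)cc(Br)c1O
F2 | step 2 | 3-bromo-4-hydroxy-5-methoxybenzyl methyl sulfone | COc1cc(CS(C)(=O)=O)cc(Br)c1O
F3 | step 2 | 2,3-dibromo-4-hydroxy-5-methoxybenzyl methyl sulfone | COc1cc(CS(C)(=O)=O)c(Br)c(Br)c1O
F4 | step 3 | 2,3-dibromo-4-hydroxy-5-methoxybenzyl alcohol | COc1cc(CO)c(Br)c(Br)c1O
F5 | step 3 | 3,4-dibromo-5-(bromomethyl)benzene-1,2-diol | BrCc1cc(O)c(O)c(Br)c1Br
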